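The earlier runs and the new flask come from a simulation on assumed constants; noise was put on by code.

| flask | substrate | free catalyst | remark | time |
|---|---|---|---|---|
| beta | 2.1 M (fed, over 30 h) | 1.4 mol% | run made earlier; the fed solution adds 0.25 times the starting volume |  |
| delta | 2.1 M (fed, over 30 h) | 2.2 mol% | run made earlier; the fed solution adds 0.25 times the starting volume |  |
| alpha | 1.1 M (fed, over 30 h) | 1 mol% | run made earlier; the fed solution adds 0.25 times the starting volume |  |
| south-west | 2.1 M (fed, over 30 h) | 1 mol% | the fed solution adds 0.25 times the starting volume | 30 h |
| east | 2.1 M | 1 mol% | everything together at the start, the whole solution of substrate included, so that from the start the volume is larger by 0.25 times the starting volume | 20 h |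

| run | time / h | target / % | substrate / % |
|---|---|---|---|
| beta | 4.00 | 1.6 | 10.8 |
| beta | 10.0 | 9.6 | 22.5 |
| beta | 20.0 | 32.0 | 35.6 |
| beta | 30.0 | 56.4 | 44.2 |
| delta | 4.00 | 3.6 | 11.1 |
| delta | 10.0 | 14.1 | 18.2 |
| delta | 20.0 | 41.2 | 24.9 |
| delta | 30.0 | 70.8 | 29.9 |
| alpha | 4.00 | 1.0 | 12.8 |
| alpha | 10.0 | 4.0 | 27.0 |
| alpha | 20.0 | 15.6 | 51.2 |
| alpha | 30.0 | 31.3 | 69.6 |

(readings scatter by 0.5 percentage points)

- charges are per starting volume, the dose included; the dosed solution carries all of it
- candidate steps: substrate + free catalyst -> catalyst intermediate; catalyst intermediate -> free catalyst + target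
- percentages count the whole charge, also what has not yet gone in

1. which one finishes higher in amount of target, in percent of the substrate charged ("neither" within 2 percentage points) (south-west / east / neither)
2. amount of target at the end, in percent of the substrate charged, south-west
3. amount of target at the end, in percent of the substrate charged, east

Late in the beta flask, at 30.0 h, the dose is all in and the ledger of the substrate can be read. Unbound substrate stands at 44.2% and target at 56.4%, together 100.6%, with 0.5 percentage points of scatter on each reading. The one remaining entry, substrate held as catalyst intermediate, is bounded by the loading of 1.4 mol%. So the target entry can be counted in turnovers: N, target percent over loading percent. N per hour is f, the turnover frequency.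

Between 20.0 h and 30.0 h, with s the unbound substrate over the volume at mid-window, the readings give:

beta: f = 1.74 h⁻¹ at s = 0.693 M

delta: f = 1.35 h⁻¹ at s = 0.476 M

The delta catalyst turns more slowly than the beta catalyst, and its solution is thinner. A curve that flattens, f = F·s/(K + s), with F the top frequency and K the concentration of half that top, passes through both windows with F = 4.94 h⁻¹ and K = 1.27 M, both as readings.

East starts at s₀ = 1.68 M, which gives the carried quantity, its starting turnover frequency f₀ = 2.81 h⁻¹. With s down to 0.840 M, half of s₀, f is 1.96 h⁻¹. The mean of the two over 20 h at 1 mol% books:

east: target ≈ 47.8%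

South-west shares its charge and dose with beta and delta, whose counts are 40.3 and 32.2. Carried straight down to its loading, the count becomes 44.3:

south-west: target ≈ 44.3%

This reckoning puts east ahead by 3.5 points, more than the margin. The forecast gives east, with 44% (41.5% to 46.5%) for south-west and 46.4% (42% to 50%) for east, a narrower gap than the one here: “The gap is marginal, slightly favouring east.”

East finishes higher, with 51.5% of target against 44.9% for south-west.

    substrate + free catalyst → catalyst intermediate (k = 3.47 M⁻¹ h⁻¹)
    catalyst intermediate → free catalyst + target (k = 6.88 h⁻¹)

At its end, the east flask holds 48.2% of the charge as unbound substrate. Over 5.0 h at 1 mol%, f₀ books 14.1% of target, and the east flask read at that time holds 14.8%.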